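## Structural features

The target 17 is a 1H-indole: a benzene ring (C3a, C4, C5, C6, C7, C7a) fused across the C3a–C7a bond to a pyrrole ring (N1, C2, C3, C3a, C7a). It has no stereocentre, so nothing stereochemical has to be set or protected. Three bromines decorate it: one at C3 of the five-membered ring and two at C4 and C6 of the benzo ring, meta to each other, with the C3 and C4 bromines crowded in a peri relationship. The fragile parts are the free N–H 3-bromoindole unit (sensitive to acid, light and oxidants) and the C–Br bonds themselves, which forbid organolithium reagents, dissolving metals, hydrogenolysis and zerovalent palladium once they are in place. The real difficulty is the 4,6-pattern: C3 is the innately nucleophilic carbon and takes bromine readily, but electrophilic bromination of an indole does not select C4 together with C6, so these two halogens have to be built in while the benzo ring is made. The feature used for this is the carbocycle C3a–C4–C5–C6–C7–C7a: opened at C5–C6 it becomes a pyrrole with a two-carbon arm on C3 (C4 and C5, C4 already bearing its bromine as a vinyl bromide) and a two-carbon arm on C2 (C7 and C6, C6 as a CBr2 group whose second bromine pays for the aromatisation), and both arms trace back to carbonyl groups.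

## Logic of the disconnections

17 ⇒ 16. The N1–S bond is cut, so that the sulfonyl group is removed last in the forward sense. It is kept to the end because it steers the metalation, tempers the pyrrole and the indole towards electrophiles and eases the ring closure. The gain is that every earlier intermediate is a non-acidic sulfonamide. The demand is cleavage by nucleophilic attack at sulfur, since reductive methods would take the C–Br bonds with them.

16 ⇒ 15 + 12. The C3–Br bond is cut because C3 is the one position where an electrophile goes by itself. This leaves only the two bromines that cannot be introduced that way and leads back to the product of the ring-forming step. The forward step has to stop at one bromine and must not touch C2 despite the peri bromine at C4.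

15 ⇒ 13 (through 14). The C5–C6 bond of the benzo ring is cut and HBr is added back across it, which turns the bicycle into a monocyclic pyrrole with a 1-bromovinyl arm and a 2,2-dibromovinyl arm. This is the strategic cut: an arene substitution problem becomes the placement of two carbonyl-derived arms on adjacent pyrrole carbons. The demand is a thermal six-electron closure that must pay for lost pyrrole aromaticity and for an inward bromine, with an acid scavenger that leaves the vinyl bromides alone.

13 ⇒ 11 + 12. The C4–Br bond is cut, the bromoalkene going back to a methyl ketone. A ketone is the natural and far more robust precursor of a 1-bromovinyl group. The cut sits directly before the ring closure because the bromoalkene would not survive bases or organometallic reagents. The forward step must exchange C=O for C(Br)=CH2 without brominating the ring or the other alkene.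

11 ⇒ 7 + 8 + 9 (through 10). The C6=C7 double bond is cut to an aldehyde and a one-carbon CBr2 donor, and the ketone is put back under its ketal. One reagent brings C6 with both bromines, and the aldehyde carbon becomes C7. The forward olefination must take the aldehyde only, which the ketal guarantees, and the ketal must then come off without a separate isolation.

7 ⇒ 3 + 4 (through 5 and 6). The bond between pyrrole C2 and the formyl carbon is cut, which leaves a pyrrole with a single substituent. C2 is the ring carbon flanked by the sulfonamide nitrogen and the ketal, so a directed deprotonation should find it. The demand is regioselectivity for C2 over C5 and no attack of the base on sulfur.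

3 ⇒ 1 + 2. The two C–O bonds of the ketal are cut, giving two commercial compounds. The ketone has to be masked because its enolisable methyl group and its carbonyl would consume the amide base, the aryllithium and the ylide. The forward step needs removal of water to drive a deactivated aryl ketone to its ketal.

## Other disconnections considered

Alternative 1: This cut removes three ring bonds at once, C3a–C7a, C4–C5 and C6–C7, and unravels both rings. The product of the key step would be 1-tosyl-4,6-bis(trimethylsilyl)indoline A1. It would be assembled by a metal-catalysed (2+2+2) cyclotrimerisation of the ynamide diyne N-ethynyl-4-methyl-N-[4-(trimethylsilyl)but-3-yn-1-yl]benzenesulfonamide A2 with ethynyltrimethylsilane A3.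

- In its favour: one catalytic step forms three C–C bonds and two rings under mild conditions. The tether fixes the C4 silyl group, and the incoming alkyne should place its silicon at C6, away from the C4 silyl group. Exchange of aryl silicon for bromine by ipso substitution is a dependable reaction type.
- Against it here: A1 is an indoline, so a dehydrogenation is needed. C4 and C6 are meta to the ring nitrogen, so ipso-bromodesilylation with 12 must outrun ordinary bromination at C5 and C7, which the nitrogen activates. The terminal ynamide of A2 is delicate and takes several steps to make. After the key step come two silicon–bromine exchanges, aromatisation, C3 bromination and detosylation, for roughly nine to ten steps in all.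
- Comparison: on structure the two plans are equal in principle, since both fix the 4,6-pattern by construction. On bond-forming efficiency and mildness of the ring-forming step the alternative is the better. On mechanism both rest on one ring-forming event not yet tried on the substrate. The chosen plan, however, delivers the bromines and the aromatic oxidation level directly from that event. On step economy the chosen plan is better by two to three steps.

Alternative 2: This cut takes N1–C7a and C3–C3a, so the five-membered ring is laid onto a ready-made dibromoarene. The product of the key step would be racemic 1-tert-butyl 2-methyl 4,6-dibromoindoline-1,2-dicarboxylate A4. Fluoride would release 3,5-dibromobenzyne A5 from 2,4-dibromo-6-(trimethylsilyl)phenyl trifluoromethanesulfonate A6. The carbamate nitrogen of methyl 2-[(tert-butoxycarbonyl)amino]acrylate A7 would add to the aryne carbon remote from the flanking bromine, and the aryl anion beside that bromine would close onto the acrylate terminus.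

- In its favour: both benzo-ring bromines are present from the first intermediate. The innate polarisation of a 3-haloaryne is exactly the regiochemistry required. The annulation runs near room temperature, and the C2 stereocentre is irrelevant because it is erased.
- Against it here: the aryl anion sits ortho to a bromide and may expel it to give a second aryne. The closure is a 5-endo addition. A4 carries a surplus ester carbon and the indoline oxidation level, so hydrolysis, decarboxylation, dehydrogenation, carbamate removal and C3 bromination must follow, the decarboxylation being the harsh one next to aryl bromides.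
- Comparison: on structure the alternative is the better, because the C4 and C6 halogens never have to be introduced. On mildness of the ring closure it is also the better, and its reaction class is at least the equal of the chosen ring closure in precedent. On mechanism it has a specific competing pathway (bromide expulsion), whereas the chosen closure is mainly threatened by slowness. On step economy the two are about equal, at seven to eight steps. More of the alternative's steps are corrective, removing a carbon and adjusting oxidation level, than constructive.

Alternative 3: This cut goes back from the indole N1–C2 bond to a quinoline in which one extra carbon stands between nitrogen and the future C2. The product of the key step would be 1-acetyl-3,4,6-tribromoindole A8. Irradiation near 390 nm would turn 4,5,7-tribromo-2-methylquinoline 1-oxide A9 into 5,6,8-tribromo-2-methyl-3,1-benzoxazepine A10, and acid in the same pot would contract A10 to A8. Mild N-deacetylation of A8 would then give 17. A9 would come from the symmetric 3,5-dibromoaniline A11 in three operations: a quinolone synthesis of the Conrad–Limpach type, replacement of the ring hydroxyl by bromine, and N-oxidation.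

- In its favour: A11 is symmetric, so the quinoline ring closure has no regiochemical question. All three bromines, including the one that becomes C3, are in place before the key step, so no late bromination is needed. The route is about five to six steps.
- Against it here: three heavy atoms should favour intersystem crossing, and the triplet manifold of N-oxides tends towards deoxygenation instead of rearrangement. C–Br photolysis may compete. The bromine para to the N-oxide is activated towards nucleophilic displacement. The peri-dibromo strain and the vinylic bromine of A10 may disturb the acid-induced contraction.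
- Comparison: on step economy the alternative is the better, by one to two steps. On structure it is the equal or the better, with every substituent fixed from a symmetric precursor. On mechanism the chosen thermal closure has a single predictable course, whereas the photochemical cascade has branching excited-state pathways that the bromines specifically aggravate. The chosen plan also needs no photochemical equipment.

Key step: step 5

Remark on the chemistry: the atom mapping of 13 onto 15 needs no correction (pyrrole C2 becomes C7a, C3 becomes C3a, the CBr2 carbon becomes C6, the acetyl carbons become C4 and C5). The acid scavenger of the ring closure is taken to be a weakly basic hindered pyridine, because amidine or alkoxide bases would turn the 2,2-dibromovinyl group into a bromoalkyne before closure.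

## Route

Step 1
Reactants: 1 3-acetyl-1-(phenylsulfonyl)pyrrole; 2 ethylene glycol
Product: 3 3-(2-methyl-1,3-dioxolan-2-yl)-1-(phenylsulfonyl)pyrrole
Conditions: TsOH·H2O (cat.), PhMe, reflux, Dean–Stark
Reagents that add atoms: ethylene glycol, OCCO
Why: Acid-catalysed ketalisation driven by azeotropic removal of water; the electron-poor N-sulfonylpyrrole tolerates the acid, and the ketal hides the enolisable ketone from the amide base, the aryllithium and the ylide of steps 2 and 3.

Step 2
Reactants: 3 3-(2-methyl-1,3-dioxolan-2-yl)-1-(phenylsulfonyl)pyrrole; 4 N,N-dimethylformamide
Product: 7 3-(2-methyl-1,3-dioxolan-2-yl)-1-(phenylsulfonyl)pyrrole-2-carbaldehyde, via 2-lithiopyrrole 5 (not isolated), via lithium hemiaminolate 6 (not isolated)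
Conditions: LiN(iPr)2 (1.2 equiv), THF, −78 °C; then DMF, −78 to 0 °C; H2O
Reagents that add atoms: N,N-dimethylformamide, CN(C)C=O
Why: Directed ortho-metalation: the C2 hydrogen is the only ring hydrogen flanked by both the N-sulfonyl group and the ketal oxygens, which should combine inductive acidification with lithium coordination, as in the 2-lithiation of 3-(1,3-dioxolan-2-yl)thiophenes and furans. Formylation of the aryllithium by the formamide stops at the hemiaminolate until the aqueous quench, so no over-addition is expected.

Step 3
Reactants: 7 3-(2-methyl-1,3-dioxolan-2-yl)-1-(phenylsulfonyl)pyrrole-2-carbaldehyde; 8 carbon tetrabromide; 9 water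
Product: 11 1-[2-(2,2-dibromovinyl)-1-(phenylsulfonyl)pyrrol-3-yl]ethanone, via dibromoalkene ketal 10 (not isolated)
Conditions: CBr4 (2 equiv), PPh3 (4 equiv), CH2Cl2, 0 °C; then 2 M aq HCl, THF, rt
Reagents that add atoms: carbon tetrabromide, BrC(Br)(Br)Br; water, O
Why: Ramirez dibromo-olefination (the first stage of the Corey–Fuchs sequence): the ylide formed from PPh3 and CBr4 undergoes a Wittig reaction with the aldehyde, the only carbonyl group on offer while the ketone is masked. The 1,1-dibromoalkene is inert to dilute aqueous acid, so the ketal can be hydrolysed in the same flask, which saves an isolation.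

Step 4
Reactants: 11 1-[2-(2,2-dibromovinyl)-1-(phenylsulfonyl)pyrrol-3-yl]ethanone; 12 bromine
Product: 13 3-(1-bromovinyl)-2-(2,2-dibromovinyl)-1-(phenylsulfonyl)pyrrole
Conditions: P(OPh)3 (1.2 equiv), Br2 (1.1 equiv), CH2Cl2, −60 °C; Et3N (1.3 equiv), then 11, −60 °C to rt
Reagents that add atoms: bromine, BrBr
Why: Conversion of an enolisable methyl ketone into its 1-bromoalkene by the triphenyl phosphite–bromine reagent: the carbonyl oxygen is transferred to phosphorus, bromide enters at carbon and Et3N removes HBr from the methyl group. All the bromine is bound to phosphorus before the substrate arrives, so the dibromoalkene and the deactivated pyrrole ring should be spared.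

Step 5
Reactants: 13 3-(1-bromovinyl)-2-(2,2-dibromovinyl)-1-(phenylsulfonyl)pyrrole
Product: 15 4,6-dibromo-1-(phenylsulfonyl)indole, via dihydroindole 14 (not isolated)
Conditions: 2,6-di-tert-butyl-4-methylpyridine (1.5 equiv), BHT (cat.), o-C6H4Cl2 (degassed), 170 °C, dark
Reagents that add atoms: none
Why: Proposed new method: the hexatriene C5H2=C4(Br)–C3a=C7a–C7H=C6Br2 of 13, whose central double bond is the pyrrole C2–C3 bond, should undergo a thermally allowed disrotatory 6π-electrocyclisation that joins C5 to C6 and closes the six-membered carbocycle as the 1,3-cyclohexadiene 14. In 14 the two C6 bromines sit on an sp3 carbon that is allylic to the C7=C7a enamide bond and next to C5H2, so ionisation of one C6–Br bond (or a concerted elimination) and removal of a C5 proton by the pyridine base should give 15 irreversibly; a prior 1,5-hydrogen shift from C5 to C7 would lead to the same arene, because C6 carries no hydrogen. The closest known reaction types are the thermal electrocyclisation of 2,3-divinylpyrroles and 2,3-divinylindoles followed by dehydrogenation, and the electrocyclisation–elimination of trienes whose terminus carries two geminal leaving groups (ketene dithioacetals, 1,1-difluoroalkenes); new here is the 1,1-dibromoalkene terminus on a pyrrole. No stereocentre is formed, so the sense of rotation has no consequence. The selectivity needed is the choice of the bromine that leaves and the order of events: only the C6 bromines ever sit on a saturated carbon beside a C–H bond, whereas the C4 bromine is vinylic in 13 and 14 and aryl in 15, and the base is too weak and too hindered to turn the dibromovinyl group into a bromoalkyne or the bromovinyl group into an alkyne before the closure. The N-sulfonyl group lowers the aromatic stabilisation that the pyrrole gives up in the transition state. The bromine of the CBr2 group that must point into the forming ring raises the barrier, hence 170 °C in a high-boiling inert solvent, with a radical inhibitor and exclusion of light and oxygen to hold back polymerisation of the vinyl bromides.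

Step 6
Reactants: 15 4,6-dibromo-1-(phenylsulfonyl)indole; 12 bromine
Product: 16 3,4,6-tribromo-1-(phenylsulfonyl)indole
Conditions: Br2 (1.05 equiv), CH2Cl2, 0 °C to rt
Reagents that add atoms: bromine, BrBr
Why: Electrophilic aromatic bromination at C3, the β-carbon of the N-sulfonyl enamine unit and the most nucleophilic position of the ring system. The sulfonyl group and the two ring bromines restrain the indole, so substitution should stop at one bromine and leave C2, C5 and C7 untouched.

Step 7
Reactants: 16 3,4,6-tribromo-1-(phenylsulfonyl)indole
Product: 17 3,4,6-tribromo-1H-indole
Conditions: NaOH (2 M aq), MeOH/THF, 50 °C; aq NH4Cl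
Reagents that add atoms: none
Why: Sulfonamide cleavage by attack of hydroxide at sulfur, eased because three bromines make the indole nitrogen a good leaving group. Aryl bromides are inert to hydroxide at this temperature, and work-up near neutral pH with protection from light respects the sensitivity of the 3-bromoindole.

## Compound list

1 | 3-acetyl-1-(phenylsulfonyl)pyrrole | CC(=O)c1ccn(S(=O)(=O)c2ccccc2)c1 | starting material
2 | ethylene glycol | OCCO | starting material
3 | 3-(2-methyl-1,3-dioxolan-2-yl)-1-(phenylsulfonyl)pyrrole | CC1(c2ccn(S(=O)(=O)c3ccccc3)c2)OCCO1 | intermediate
4 | N,N-dimethylformamide | CN(C)C=O | starting material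
5 | 2-lithio-3-(2-methyl-1,3-dioxolan-2-yl)-1-(phenylsulfonyl)pyrrole (not isolated) | [Li]c1c(C2(C)OCCO2)ccn1S(=O)(=O)c1ccccc1 | intermediate
6 | lithium (dimethylamino)[3-(2-methyl-1,3-dioxolan-2-yl)-1-(phenylsulfonyl)pyrrol-2-yl]methanolate (racemic, not isolated) | [Li]OC(N(C)C)c1c(C2(C)OCCO2)ccn1S(=O)(=O)c1ccccc1 | intermediate
7 | 3-(2-methyl-1,3-dioxolan-2-yl)-1-(phenylsulfonyl)pyrrole-2-carbaldehyde | O=Cc1c(C2(C)OCCO2)ccn1S(=O)(=O)c1ccccc1 | intermediate
8 | carbon tetrabromide | BrC(Br)(Br)Br | starting material
9 | water | O | starting material
10 | 2-(2,2-dibromovinyl)-3-(2-methyl-1,3-dioxolan-2-yl)-1-(phenylsulfonyl)pyrrole (not isolated) | BrC(Br)=Cc1c(C2(C)OCCO2)ccn1S(=O)(=O)c1ccccc1 | intermediate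
11 | 1-[2-(2,2-dibromovinyl)-1-(phenylsulfonyl)pyrrol-3-yl]ethanone | CC(=O)c1ccn(S(=O)(=O)c2ccccc2)c1C=C(Br)Br | intermediate
12 | bromine | BrBr | starting material
13 | 3-(1-bromovinyl)-2-(2,2-dibromovinyl)-1-(phenylsulfonyl)pyrrole | C=C(Br)c1ccn(S(=O)(=O)c2ccccc2)c1C=C(Br)Br | intermediate
14 | 4,6,6-tribromo-1-(phenylsulfonyl)-5,6-dihydro-1H-indole (not isolated) | BrC1=C2C=CN(S(=O)(=O)c3ccccc3)C2=CC(Br)(Br)C1 | intermediate
15 | 4,6-dibromo-1-(phenylsulfonyl)indole | Brc1cc(Br)c2ccn(S(=O)(=O)c3ccccc3)c2c1 | intermediate
16 | 3,4,6-tribromo-1-(phenylsulfonyl)indole | Brc1cc(Br)c2c(Br)cn(S(=O)(=O)c3ccccc3)c2c1 | intermediate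
17 | 3,4,6-tribromo-1H-indole | Brc1cc(Br)c2c(Br)c[nH]c2c1 | target

## Step count and least certain steps

Total step count: 7 steps. Longest linear sequence: 7 steps (from 1).

Step 5 (key step, proposed new method). The closure may be slower than the thermal decay of the triene, through loss of HBr from the vinyl bromides to give alkynes or through radical polymerisation. The cause is that one bromine of the CBr2 terminus must turn into the forming ring and pyrrole aromaticity is given up in the transition state. The fallback uses known chemistry and makes the five-membered ring last on a ready-made dibromoarene; it sets out from 4 and comes back to the route at 15. 4 is converted into N,N-dimethylformamide dimethyl acetal F1 (dimethyl sulfate, then NaOMe). F1 condenses at 110 °C, with loss of methanol, with the acidic methyl group of 2,4-dibromo-6-nitrotoluene F2 to give the enamine (E)-2-(2,4-dibromo-6-nitrophenyl)-N,N-dimethylethenamine F3. Reduction of the nitro group with Fe powder in AcOH, which leaves aryl bromides alone, is followed by ring closure with loss of dimethylamine to 4,6-dibromo-1H-indole F4 (Leimgruber–Batcho indole synthesis). NaH and PhSO2Cl in THF then give 15.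

Step 2. Deprotonation may take place at the less hindered C5 position, or on the phenylsulfonyl ring, in competition with C2, because the ketal is bulky and only a moderate directing group; the formyl group would then enter at the wrong carbon. The fallback uses a silicon blocking group; it sets out from 3 and comes back at 7. LiN(iPr)2 in the presence of Me3SiCl at −78 °C silylates the position that lithiates first and should give 4-(2-methyl-1,3-dioxolan-2-yl)-1-(phenylsulfonyl)-2-(trimethylsilyl)pyrrole F5. The only α-hydrogen left is then the one at the desired carbon, so a second lithiation and quench with 4 should give 3-(2-methyl-1,3-dioxolan-2-yl)-1-(phenylsulfonyl)-5-(trimethylsilyl)pyrrole-2-carbaldehyde F6. Buffered fluoride (Bu4NF/AcOH, THF, 0 °C) removes the silyl group and returns 7.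

Step 4. Activation of the carbonyl group may be incomplete, because the acetyl group is conjugated with the pyrrole and is a poor electrophile, or HBr may add to the new bromoalkene. The fallback makes the bromoalkene from an alkene instead of from the carbonyl group; it sets out from 11 and comes back at 13. NaBH4 (MeOH, 0 °C) reduces the ketone to racemic 1-[2-(2,2-dibromovinyl)-1-(phenylsulfonyl)pyrrol-3-yl]ethanol F7. Dehydration with the Burgess reagent (PhMe, 60 °C) gives 2-(2,2-dibromovinyl)-1-(phenylsulfonyl)-3-vinylpyrrole F8. Addition of 12 (CH2Cl2, −78 °C) to the styrene-like double bond, which is far more electron-rich than the dibromoalkene, gives racemic 3-(1,2-dibromoethyl)-2-(2,2-dibromovinyl)-1-(phenylsulfonyl)pyrrole F9. K2CO3 in MeOH/THF then removes the acidic benzylic hydrogen together with the primary bromide, the standard way to 1-bromovinyl arenes, and gives 13.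

## Further compounds

F1 | step 5 | N,N-dimethylformamide dimethyl acetal | COC(OC)N(C)C
F2 | step 5 | 2,4-dibromo-6-nitrotoluene | Cc1c(Br)cc(Br)cc1[N+](=O)[O-]
F3 | step 5 | (E)-2-(2,4-dibromo-6-nitrophenyl)-N,N-dimethylethenamine | CN(C)/C=C/c1c(Br)cc(Br)cc1[N+](=O)[O-]
F4 | step 5 | 4,6-dibromo-1H-indole | Brc1cc(Br)c2cc[nH]c2c1
F5 | step 2 | 4-(2-methyl-1,3-dioxolan-2-yl)-1-(phenylsulfonyl)-2-(trimethylsilyl)pyrrole | CC1(c2cc([Si](C)(C)C)n(S(=O)(=O)c3ccccc3)c2)OCCO1
F6 | step 2 | 3-(2-methyl-1,3-dioxolan-2-yl)-1-(phenylsulfonyl)-5-(trimethylsilyl)pyrrole-2-carbaldehyde | CC1(c2cc([Si](C)(C)C)n(S(=O)(=O)c3ccccc3)c2C=O)OCCO1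
F7 | step 4 | 1-[2-(2,2-dibromovinyl)-1-(phenylsulfonyl)pyrrol-3-yl]ethanol (racemic) | CC(O)c1ccn(S(=O)(=O)c2ccccc2)c1C=C(Br)Br
F8 | step 4 | 2-(2,2-dibromovinyl)-1-(phenylsulfonyl)-3-vinylpyrrole | C=Cc1ccn(S(=O)(=O)c2ccccc2)c1C=C(Br)Br
F9 | step 4 | 3-(1,2-dibromoethyl)-2-(2,2-dibromovinyl)-1-(phenylsulfonyl)pyrrole (racemic) | BrCC(Br)c1ccn(S(=O)(=O)c2ccccc2)c1C=C(Br)Br
A1 | alternative 1 | 1-tosyl-4,6-bis(trimethylsilyl)indoline | C[Si](C)(C)c1cc([Si](C)(C)C)c2CCN(S(=O)(=O)c3ccc(C)cc3)c2c1
A2 | alternative 1 | N-ethynyl-4-methyl-N-[4-(trimethylsilyl)but-3-yn-1-yl]benzenesulfonamide | C#CN(CCC#C[Si](C)(C)C)S(=O)(=O)c1ccc(C)cc1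
A3 | alternative 1 | ethynyltrimethylsilane | C#C[Si](C)(C)C
A4 | alternative 2 | 1-tert-butyl 2-methyl 4,6-dibromoindoline-1,2-dicarboxylate (racemic) | COC(=O)C1Cc2c(Br)cc(Br)cc2N1C(=O)OC(C)(C)C
A5 | alternative 2 | 3,5-dibromobenzyne | BrC1=CC(Br)=CC#C1
A6 | alternative 2 | 2,4-dibromo-6-(trimethylsilyl)phenyl trifluoromethanesulfonate | C[Si](C)(C)c1cc(Br)cc(Br)c1OS(=O)(=O)C(F)(F)F
A7 | alternative 2 | methyl 2-[(tert-butoxycarbonyl)amino]acrylate | C=C(NC(=O)OC(C)(C)C)C(=O)OC
A8 | alternative 3 | 1-acetyl-3,4,6-tribromoindole | CC(=O)n1cc(Br)c2c(Br)cc(Br)cc21
A9 | alternative 3 | 4,5,7-tribromo-2-methylquinoline 1-oxide | Cc1cc(Br)c2c(Br)cc(Br)cc2[n+]1[O-]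
A10 | alternative 3 | 5,6,8-tribromo-2-methyl-3,1-benzoxazepine | CC1=Nc2cc(Br)cc(Br)c2C(Br)=CO1
A11 | alternative 3 | 3,5-dibromoaniline | Nc1cc(Br)cc(Br)c1
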